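## Retrosynthetic overview

- **Feature:** ring A is a phloroglucinol with oxygen on C5, C7 and C8a. The prenyl group on C8 lies between C7–O and C8a–O. The 8- versus 6-prenyl question therefore comes down to which oxygen ortho to C4a (C8a–O or C5–O) becomes O1.
- **Ring C (made last):** O1–C2 comes from cyclodehydration. C2–C3 comes from Baker–Venkataraman acyl transfer out of a C8a–O 4-(methoxymethoxy)benzoate. C3–C4 comes from a hydroxymethyl-anion equivalent, and C4–C4a from ortho-formylation of the single free phenol.
- **Ring A (made first):** benzannulation of 3-ethoxycyclobutenone with the prenyl triisopropylsiloxyalkyne forms C8–C8a, C6–C7 and C4a–C8a. It leaves C8a–OH free, C7–O silylated and C5–O ethylated.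
- **Fragments:** the siloxyalkyne comes from 4-methylpent-3-enoic acid by ester-to-ynolate homologation. Ring B is bought as 4-hydroxybenzoic acid.
- **Ring order:** B (purchased), A (step 3), C (step 10). Unmasking follows at C3–O/C4'–O (step 10), C5–O (step 11) and C7–O (step 12).

Key step: step 3

Assumption: 3-ethoxycyclobut-2-en-1-one and tributyl[(methoxymethoxy)methyl]stannane are taken as purchasable; flavonol numbering (O1, C2 to C8a) is used for ring atoms in precursors too; the target has no stereocentre.

## Route

Step 1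
Reactants: 1 4-methylpent-3-enoic acid
Product: 2 ethyl 4-methylpent-3-enoate
Conditions: EtI, K2CO3, DMF, rt
Reagents that add atoms: iodoethane, CCI
Why: Carboxylate O-alkylation (SN2) under weakly basic conditions esterifies the acid without the mineral acid that would lactonise it through the tertiary cation or move the double bond into conjugation.

Step 2
Reactants: 2 ethyl 4-methylpent-3-enoate; 3 triisopropylsilyl chloride
Product: 6 triisopropyl[(5-methylhex-4-en-1-yn-1-yl)oxy]silane, via dibromoenolate 4 (not isolated), via lithium ynolate 5 (not isolated)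
Conditions: CH2Br2, lithium 2,2,6,6-tetramethylpiperidide, THF, −78 °C, then 2; n-BuLi, −78 °C → rt; 3, −78 °C → rt; H2O
Reagents that add atoms: dibromomethane, BrCBr
Why: Kowalski ester homologation stopped at the ynolate, in which LiCHBr2 adds to the ester, loss of ethoxide and deprotonation give 4, bromine–lithium exchange triggers the 1,2-shift of the prenyl group with loss of LiBr to give 5, and the bulky silyl chloride traps 5 on oxygen rather than on carbon.

Step 3
Reactants: 6 triisopropyl[(5-methylhex-4-en-1-yn-1-yl)oxy]silane; 7 3-ethoxycyclobut-2-en-1-one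
Product: 12 5-ethoxy-2-(3-methylbut-2-enyl)-3-(triisopropylsilyloxy)phenol, via vinylketene 8 (not isolated), via vinylcyclobutenone 9 (not isolated), via dienylketene 10 (not isolated), via cyclohexadienone 11 (not isolated)
Conditions: 6 (1.3 equiv), slow addition of 7, toluene, 80 → 110 °C, sealed tube, Ar
Reagents that add atoms: none
Why: Danheiser benzannulation: heat opens 7 by 4π electrocyclic cleavage of its C1–C4 bond to vinylketene 8, and the nucleophilic, prenyl-bearing carbon of ynol ether 6 attacks the ketene carbonyl carbon in a (2+2) cycloaddition that forms C8–C8a and C6–C7 and gives vinylcyclobutenone 9. A second 4π opening turns 9 into dienylketene 10, ring A closes by thermal disrotatory 6π electrocyclisation with formation of C4a–C8a, and dienone 11 tautomerises to phenol 12. The closest known reaction type is the same annulation of 3-alkylcyclobutenones with 2-alkyl triisopropylsiloxyalkynes, which gives 2,5-dialkylresorcinol monosilyl ethers, and an alkoxy group on C3 is known not to block thermal cyclobutenone opening in the squarate-derived series. No stereocentre survives, because C4 of 9 is formed racemic and becomes sp2 on ring opening. The selectivity needed is the orientation of the (2+2) step, and the oxygen-donor polarisation of 6 secures it, so that the old ketene carbonyl becomes the free C8a–OH next to the prenyl group, the siloxy carbon becomes C7 and the ethoxy carbon C5. Slow addition of 7 to an excess of 6 keeps the concentration of 8 low, which should hold back its dimerisation and the acylation of 12.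

Step 4
Reactants: 12 5-ethoxy-2-(3-methylbut-2-enyl)-3-(triisopropylsilyloxy)phenol
Product: 13 6-ethoxy-2-hydroxy-3-(3-methylbut-2-enyl)-4-(triisopropylsilyloxy)benzaldehyde
Conditions: MgCl2, Et3N, (CH2O)n, MeCN, reflux; cold 1 M HCl
Reagents that add atoms: paraformaldehyde (as formaldehyde), C=O
Why: Casnati–Skattebøl ortho-formylation, in which the magnesium phenoxide delivers formaldehyde only ortho to the free hydroxyl, where C4a is the single open site because the other ortho carbon carries the prenyl group, and a second formaldehyde oxidises the benzylic alkoxide by hydride transfer in a medium that leaves alkene and silyl ether alone.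

Step 5
Reactants: 13 6-ethoxy-2-hydroxy-3-(3-methylbut-2-enyl)-4-(triisopropylsilyloxy)benzaldehyde; 14 tributyl[(methoxymethoxy)methyl]stannane
Product: 16 3-ethoxy-2-[1-hydroxy-2-(methoxymethoxy)ethyl]-6-(3-methylbut-2-enyl)-5-(triisopropylsilyloxy)phenol (racemic), via (methoxymethoxy)methyllithium 15 (not isolated)
Conditions: 14 (2.4 equiv), n-BuLi (2.3 equiv), THF, −78 °C; then 13, −78 → −40 °C; H2O; crude product taken on
Reagents that add atoms: none
Why: Tin–lithium exchange gives the hydroxymethyl-anion equivalent 15, whose first equivalent deprotonates the phenol and whose second adds 1,2 to the aldehyde to form C3–C4, and the new carbinol centre is formed racemic and is erased in step 6.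

Step 6
Reactants: 16 3-ethoxy-2-[1-hydroxy-2-(methoxymethoxy)ethyl]-6-(3-methylbut-2-enyl)-5-(triisopropylsilyloxy)phenol
Product: 17 1-[6-ethoxy-2-hydroxy-3-(3-methylbut-2-enyl)-4-(triisopropylsilyloxy)phenyl]-2-(methoxymethoxy)ethan-1-one
Conditions: activated MnO2 (excess), CH2Cl2, rt
Reagents that add atoms: none
Why: Heterogeneous MnO2 oxidation is selective for the electron-rich benzylic alcohol, and its neutral medium avoids ionisation to the ortho-quinone methide and spares the trisubstituted alkene, the acetal and the silyl ether.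

Step 7
Reactants: 18 4-hydroxybenzoic acid
Product: 20 4-(methoxymethoxy)benzoic acid, via methoxymethyl ester 19 (not isolated)
Conditions: MOMCl (2.5 equiv), i-Pr2NEt, CH2Cl2, 0 °C → rt; then NaOH, MeOH/H2O, rt; 1 M HCl to pH 4, 0 °C
Reagents that add atoms: chloromethyl methyl ether, COCCl; sodium hydroxide, [Na+].[OH-]
Why: Double O-alkylation followed by saponification in the same flask removes only the labile acetal ester, because the aryl methoxymethyl ether is stable to base.

Step 8
Reactants: 17 1-[6-ethoxy-2-hydroxy-3-(3-methylbut-2-enyl)-4-(triisopropylsilyloxy)phenyl]-2-(methoxymethoxy)ethan-1-one; 20 4-(methoxymethoxy)benzoic acid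
Product: 21 3-ethoxy-2-[(methoxymethoxy)acetyl]-6-(3-methylbut-2-enyl)-5-(triisopropylsilyloxy)phenyl 4-(methoxymethoxy)benzoate
Conditions: EDC·HCl, DMAP, CH2Cl2, rt
Reagents that add atoms: none
Why: Steglich esterification, in which the acylpyridinium from DMAP is reactive enough for the hindered, hydrogen-bonded C8a–OH (the only free hydroxyl) and no acid chloride step endangers the acetal groups.

Step 9
Reactants: 21 3-ethoxy-2-[(methoxymethoxy)acetyl]-6-(3-methylbut-2-enyl)-5-(triisopropylsilyloxy)phenyl 4-(methoxymethoxy)benzoate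
Product: 22 1-[6-ethoxy-2-hydroxy-3-(3-methylbut-2-enyl)-4-(triisopropylsilyloxy)phenyl]-2-(methoxymethoxy)-3-[4-(methoxymethoxy)phenyl]propane-1,3-dione (racemic)
Conditions: LiN(SiMe3)2 (2.5 equiv), THF, −78 → −10 °C; AcOH quench
Reagents that add atoms: none
Why: Baker–Venkataraman rearrangement, in which the alpha-alkoxy ketone enolate attacks the neighbouring aryl ester through a six-membered transition state to form C2–C3 and free the C8a phenoxide, the non-nucleophilic base spares the aryl silyl ether, and the diketone methine is a labile racemic centre that becomes sp2 in step 10.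

Step 10
Reactants: 22 1-[6-ethoxy-2-hydroxy-3-(3-methylbut-2-enyl)-4-(triisopropylsilyloxy)phenyl]-2-(methoxymethoxy)-3-[4-(methoxymethoxy)phenyl]propane-1,3-dione
Product: 23 5-ethoxy-3-hydroxy-2-(4-hydroxyphenyl)-8-(3-methylbut-2-enyl)-7-(triisopropylsilyloxy)-4H-chromen-4-one
Conditions: HCl (1.25 M in MeOH), THF, 45 °C
Reagents that add atoms: none
Why: Acid-catalysed cyclodehydration closes ring C from the only free phenol (C8a–OH) onto the aroyl carbonyl while the same acid transacetalises both methoxymethyl groups, and because C5–O is still ethylated only the 8-prenyl isomer can form, while the silylated C7–O cannot add to the prenyl alkene.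

Step 11
Reactants: 23 5-ethoxy-3-hydroxy-2-(4-hydroxyphenyl)-8-(3-methylbut-2-enyl)-7-(triisopropylsilyloxy)-4H-chromen-4-one
Product: 24 3,5-dihydroxy-2-(4-hydroxyphenyl)-8-(3-methylbut-2-enyl)-7-(triisopropylsilyloxy)-4H-chromen-4-one
Conditions: MgI2·OEt2 (excess), THF/toluene, reflux; aqueous work-up
Reagents that add atoms: none
Why: Chelation-assisted ether cleavage, in which magnesium held between C4=O and C5–O activates only the peri ether and iodide removes the ethyl group by SN2, a reagent type known to unmask C5 alkyl ethers of 8-prenylated flavonoids with the prenyl chain intact.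

Step 12
Reactants: 24 3,5-dihydroxy-2-(4-hydroxyphenyl)-8-(3-methylbut-2-enyl)-7-(triisopropylsilyloxy)-4H-chromen-4-one
Product: 25 8-prenylkaempferol
Conditions: n-Bu4NF, AcOH, THF, 0 °C
Reagents that add atoms: none
Why: Fluoride-induced cleavage of the aryl silyl ether is fast for a phenol para to a carbonyl, and the acetic acid buffer keeps the polyphenol protonated and away from base-promoted oxidation.

## Compound list

1 | 4-methylpent-3-enoic acid | CC(C)=CCC(=O)O | starting material
2 | ethyl 4-methylpent-3-enoate | CCOC(=O)CC=C(C)C | intermediate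
3 | triisopropylsilyl chloride | CC(C)[Si](Cl)(C(C)C)C(C)C | starting material
4 | lithium 1,1-dibromo-5-methylhexa-1,4-dien-2-olate | [Li+].[O-]C(CC=C(C)C)=C(Br)Br | intermediate
5 | lithium 5-methylhex-4-en-1-yn-1-olate | [Li+].[O-]C#CCC=C(C)C | intermediate
6 | triisopropyl[(5-methylhex-4-en-1-yn-1-yl)oxy]silane | CC(C)=CCC#CO[Si](C(C)C)(C(C)C)C(C)C | intermediate
7 | 3-ethoxycyclobut-2-en-1-one | CCOC1=CC(=O)C1 | starting material
8 | 3-ethoxybuta-1,3-dien-1-one | C=C(OCC)C=C=O | intermediate
9 | 4-(1-ethoxyethenyl)-2-(3-methylbut-2-enyl)-3-(triisopropylsilyloxy)cyclobut-2-en-1-one (racemic) | C=C(OCC)C1C(=O)C(CC=C(C)C)=C1O[Si](C(C)C)(C(C)C)C(C)C | intermediate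
10 | (3E)-5-ethoxy-2-(3-methylbut-2-enyl)-3-(triisopropylsilyloxy)hexa-1,3,5-trien-1-one | O=C=C(CC=C(C)C)/C(O[Si](C(C)C)(C(C)C)C(C)C)=C\C(=C)OCC | intermediate
11 | 5-ethoxy-2-(3-methylbut-2-enyl)-3-(triisopropylsilyloxy)cyclohexa-2,4-dien-1-one | O=C1CC(OCC)=CC(O[Si](C(C)C)(C(C)C)C(C)C)=C1CC=C(C)C | intermediate
12 | 5-ethoxy-2-(3-methylbut-2-enyl)-3-(triisopropylsilyloxy)phenol | CC(C)=CCc1c(O)cc(OCC)cc1O[Si](C(C)C)(C(C)C)C(C)C | intermediate
13 | 6-ethoxy-2-hydroxy-3-(3-methylbut-2-enyl)-4-(triisopropylsilyloxy)benzaldehyde | CC(C)=CCc1c(O)c(C=O)c(OCC)cc1O[Si](C(C)C)(C(C)C)C(C)C | intermediate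
14 | tributyl[(methoxymethoxy)methyl]stannane | CCCC[Sn](CCCC)(CCCC)COCOC | starting material
15 | (methoxymethoxy)methyllithium | [Li]COCOC | intermediate
16 | 3-ethoxy-2-[1-hydroxy-2-(methoxymethoxy)ethyl]-6-(3-methylbut-2-enyl)-5-(triisopropylsilyloxy)phenol (racemic) | CC(C)=CCc1c(O)c(C(O)COCOC)c(OCC)cc1O[Si](C(C)C)(C(C)C)C(C)C | intermediate
17 | 1-[6-ethoxy-2-hydroxy-3-(3-methylbut-2-enyl)-4-(triisopropylsilyloxy)phenyl]-2-(methoxymethoxy)ethan-1-one | CC(C)=CCc1c(O)c(C(=O)COCOC)c(OCC)cc1O[Si](C(C)C)(C(C)C)C(C)C | intermediate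
18 | 4-hydroxybenzoic acid | O=C(O)c1ccc(O)cc1 | starting material
19 | methoxymethyl 4-(methoxymethoxy)benzoate | COCOC(=O)c1ccc(OCOC)cc1 | intermediate
20 | 4-(methoxymethoxy)benzoic acid | COCOc1ccc(C(=O)O)cc1 | intermediate
21 | 3-ethoxy-2-[(methoxymethoxy)acetyl]-6-(3-methylbut-2-enyl)-5-(triisopropylsilyloxy)phenyl 4-(methoxymethoxy)benzoate | CC(C)=CCc1c(OC(=O)c2ccc(OCOC)cc2)c(C(=O)COCOC)c(OCC)cc1O[Si](C(C)C)(C(C)C)C(C)C | intermediate
22 | 1-[6-ethoxy-2-hydroxy-3-(3-methylbut-2-enyl)-4-(triisopropylsilyloxy)phenyl]-2-(methoxymethoxy)-3-[4-(methoxymethoxy)phenyl]propane-1,3-dione (racemic) | CC(C)=CCc1c(O)c(C(=O)C(OCOC)C(=O)c2ccc(OCOC)cc2)c(OCC)cc1O[Si](C(C)C)(C(C)C)C(C)C | intermediate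
23 | 5-ethoxy-3-hydroxy-2-(4-hydroxyphenyl)-8-(3-methylbut-2-enyl)-7-(triisopropylsilyloxy)-4H-chromen-4-one | CC(C)=CCc1c(O[Si](C(C)C)(C(C)C)C(C)C)cc(OCC)c2c(=O)c(O)c(-c3ccc(O)cc3)oc12 | intermediate
24 | 3,5-dihydroxy-2-(4-hydroxyphenyl)-8-(3-methylbut-2-enyl)-7-(triisopropylsilyloxy)-4H-chromen-4-one | CC(C)=CCc1c(O[Si](C(C)C)(C(C)C)C(C)C)cc(O)c2c(=O)c(O)c(-c3ccc(O)cc3)oc12 | intermediate
25 | 8-prenylkaempferol | CC(C)=CCc1c(O)cc(O)c2c(=O)c(O)c(-c3ccc(O)cc3)oc12 | target

## Step count and risks

Total step count: 12.
Longest linear sequence: 11 (steps 1–6 and 8–12; step 7 is the side branch).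

### Steps most likely to fail

**1. Step 3**
- **What may go wrong:** the vinylogous-ester stabilisation of 7 may push its ring opening to temperatures at which the siloxyalkyne suffers an oxygen-to-carbon silyl shift. The vinylketene may also be lost to dimerisation and to acylation of the product phenol.
- **Fallback:** the vinylketene is generated by photochemical Wolff rearrangement instead of thermal ring opening (the diazoketone variant of the benzannulation). It sets out from siloxyalkyne 6 and comes back at phenol 12.
  - Ethyl vinyl ether is lithiated (t-BuLi, THF, −78 → 0 °C) to 1-ethoxyvinyllithium F1. This is acylated with N-methoxy-N-methylacetamide to 3-ethoxybut-3-en-2-one F2.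
  - F2 is trifluoroacetylated (LiN(SiMe3)2, CF3CO2CH2CF3, THF, −78 °C) to 5-ethoxy-1,1,1-trifluorohex-5-ene-2,4-dione F3.
  - Detrifluoroacetylative diazo transfer (MsN3, Et3N, H2O, MeCN) gives 1-diazo-3-ethoxybut-3-en-2-one F4.
  - Irradiation of F4 with 6 in CH2Cl2 at room temperature should release the same vinylketene 8 and let it add to 6 to give 9. Brief heating at 80 °C then carries 9 through 10 and 11 to 12.

**2. Step 2**
- **What may go wrong:** the lithium amide or LiCHBr2 may deprotonate the doubly activated C2 methylene of 2 in competition with carbonyl addition. This would be accompanied by drift of the double bond into conjugation.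
- **Fallback:** the ynolate is made by oxygenation of a terminal acetylide instead of ester homologation. It sets out from silyl chloride 3 (with purchased prenyl bromide as the new carbon source) and comes back at lithium ynolate 5.
  - Prenyl bromide is coupled with ethynylmagnesium bromide (CuCl cat., THF) to 5-methylhex-4-en-1-yne F5.
  - n-BuLi converts F5 into lithium 5-methylhex-4-en-1-yn-1-ide F6.
  - F6 is oxygenated with lithium tert-butyl peroxide F7 (from t-BuOOH and LiN(SiMe3)2, THF, −78 → 0 °C) to 5.
  - Ynolate 5 is silylated with 3 as in step 2 to give 6.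

**3. Step 11**
- **What may go wrong:** SN2 displacement at the ethyl carbon is slower than at a methyl carbon. Magnesium may be diverted into the C3–O/C4=O chelate. Acid could hydrate or cyclise the prenyl chain if the silyl ether is lost.
- **Fallback:** the acidic hydroxyls are capped so that a stronger boron Lewis acid can be used without releasing protic acid, and so that C4=O/C5–O is the only bidentate site. It sets out from 23 and comes back at 24.
  - Ac2O, pyridine and DMAP give 4-[3-acetoxy-5-ethoxy-8-(3-methylbut-2-enyl)-4-oxo-7-(triisopropylsilyloxy)-4H-chromen-2-yl]phenyl acetate F8.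
  - BCl3 (CH2Cl2, −78 → 0 °C) cleaves the chelated peri ether to 4-[3-acetoxy-5-hydroxy-8-(3-methylbut-2-enyl)-4-oxo-7-(triisopropylsilyloxy)-4H-chromen-2-yl]phenyl acetate F9.
  - K2CO3 in MeOH at 0 °C removes both acetates to give 24. Any material that also loses silicon here is already the target 25.

## Further compounds

F1 | step 3 | 1-ethoxyvinyllithium | [Li]C(=C)OCC
F2 | step 3 | 3-ethoxybut-3-en-2-one | C=C(OCC)C(C)=O
F3 | step 3 | 5-ethoxy-1,1,1-trifluorohex-5-ene-2,4-dione | C=C(OCC)C(=O)CC(=O)C(F)(F)F
F4 | step 3 | 1-diazo-3-ethoxybut-3-en-2-one | C=C(OCC)C(=O)C=[N+]=[N-]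
F5 | step 2 | 5-methylhex-4-en-1-yne | C#CCC=C(C)C
F6 | step 2 | lithium 5-methylhex-4-en-1-yn-1-ide | [Li]C#CCC=C(C)C
F7 | step 2 | lithium tert-butyl peroxide | [Li+].[O-]OC(C)(C)C
F8 | step 11 | 4-[3-acetoxy-5-ethoxy-8-(3-methylbut-2-enyl)-4-oxo-7-(triisopropylsilyloxy)-4H-chromen-2-yl]phenyl acetate | CC(C)=CCc1c(O[Si](C(C)C)(C(C)C)C(C)C)cc(OCC)c2c(=O)c(OC(C)=O)c(-c3ccc(OC(C)=O)cc3)oc12
F9 | step 11 | 4-[3-acetoxy-5-hydroxy-8-(3-methylbut-2-enyl)-4-oxo-7-(triisopropylsilyloxy)-4H-chromen-2-yl]phenyl acetate | CC(C)=CCc1c(O[Si](C(C)C)(C(C)C)C(C)C)cc(O)c2c(=O)c(OC(C)=O)c(-c3ccc(OC(C)=O)cc3)oc12
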